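**Plan**

- Retrosynthetic cuts: C12–C13 (alkylation of a lactone enolate), then C9–C11 and C8=C17 on a ring B 8-en-7-one, then C4–C5 and C3–C4 in one operation, last the C10–C1 bond of an allyl group on a ring made from cyclohexane-1,3-dione.
- Enabling feature: C4 carries two identical CH2OH groups and sits between C5–H and C3–OH. It can therefore be the central carbon of a malonate joined to an enone β-carbon (C5 of ring B) and to an aldehyde carbon (C3), which closes ring A.
- Forward order: ring B first (vinylogous ester, then γ-quaternary cyclohexenone with the C1–C3 aldehyde arm), ring A by the malonate annulation, then ring B dressing (C8–C9 enone, C9 vinyl, C8 methylene, C7 deoxygenation), ester reduction, butenolide last.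
- Stereochemistry: C10 from an enantioselective palladium-catalysed decarboxylative allylation; C5 (cis fusion) and C3 in the annulation, relative to C10; C9 from copper-mediated addition on the convex face of the cis-decalin.

Key step: step 8

**Conventions and assumptions**

- Labdane numbering is used for the bicyclic compounds: ring A = C1–C5, C10; ring B = C5–C10; C17 = methylene carbon on C8; C18/C19 = the two carbons on C4; C20 = methyl on C10; side chain C11–C16. "α" is the face that carries C20.
- The target as written has H5, O3, C11 and C20 all α, i.e. a cis-fused decalin, (3R,5R,9R,10S); the route is built for this.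
- The sense of induction in step 4 is taken from the 2-methylcyclohexanone series, where the (S)-ligand gives the (S)-ketone; on that basis the (R)-ligand is specified.

**Route**

Step 1
Reactants: 1 cyclohexane-1,3-dione
Product: 2 3-isobutoxycyclohex-2-en-1-one
Conditions: i-BuOH, p-TsOH (cat.), toluene, reflux, Dean–Stark
Reagents that add atoms: isobutanol, CC(C)CO
Why: Acid-catalysed enol etherification of the enolised 1,3-dione, driven by azeotropic removal of water, gives the vinylogous ester.

Step 2
Reactants: 2 3-isobutoxycyclohex-2-en-1-one; 3 allyl chloroformate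
Product: 5 allyl 4-isobutoxy-2-oxocyclohex-3-ene-1-carboxylate, via lithium dienolate 4 (not isolated)
Conditions: LiN(i-Pr)2 (2.1 equiv), THF, −78 °C; then ClCO2CH2CH=CH2, −78 → 0 °C; aq NH4Cl
Reagents that add atoms: allyl chloroformate (compound 3), C=CCOC(=O)Cl
Why: Kinetic deprotonation at the only enolisable α' position and C-acylation of the lithium enolate (Claisen-type acylation) should give the β-keto ester, the second equivalent of base taking up its acidic proton.

Step 3
Reactants: 5 allyl 4-isobutoxy-2-oxocyclohex-3-ene-1-carboxylate; 6 iodomethane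
Product: 7 allyl 4-isobutoxy-1-methyl-2-oxocyclohex-3-ene-1-carboxylate (racemic)
Conditions: K2CO3, MeI, acetone, 50 °C
Reagents that add atoms: iodomethane (compound 6), CI
Why: C-alkylation (SN2) of the stabilised β-keto ester enolate builds the quaternary carbon as a racemate, which is acceptable because the next step passes through an achiral enolate.

Step 4
Reactants: 7 allyl 4-isobutoxy-1-methyl-2-oxocyclohex-3-ene-1-carboxylate
Product: 8 (R)-6-allyl-3-isobutoxy-6-methylcyclohex-2-en-1-one
Conditions: Pd2(dba)3 (2.5 mol %), (R)-t-BuPHOX [(R)-4-tert-butyl-2-(2-diphenylphosphinophenyl)-4,5-dihydrooxazole] (6.25 mol %), toluene, 30 °C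
Reagents that add atoms: none
Why: Enantioselective decarboxylative allylic alkylation (Tsuji allylation with a chiral phosphinooxazoline): both enantiomers of 7 ionise and lose CO2 to the same palladium enolate/π-allyl pair, and the ligand-controlled C–C bond formation sets the C10 quaternary centre.

Step 5
Reactants: 8 (R)-6-allyl-3-isobutoxy-6-methylcyclohex-2-en-1-one
Product: 10 (R)-4-allyl-4-methylcyclohex-2-en-1-one, via allylic alcohol 9 (not isolated)
Conditions: LiAlH4, Et2O, 0 °C; then 10% aq HCl, 23 °C
Reagents that add atoms: water, O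
Why: Stork–Danheiser 1,3-carbonyl transposition (1,2-reduction of the vinylogous ester, then acid hydrolysis of the enol ether with loss of water) should give the γ-quaternary enone without touching the quaternary centre.

Step 6
Reactants: 10 (R)-4-allyl-4-methylcyclohex-2-en-1-one
Product: 12 (4S)-4-(3-hydroxypropyl)-4-methylcyclohex-2-en-1-ol (mixture of C1 epimers), via bis-borane adduct 11 (not isolated)
Conditions: 9-BBN (2.5 equiv), THF, 0 → 23 °C; then 3 M aq NaOH, 30% H2O2, 0 → 23 °C
Reagents that add atoms: hydrogen peroxide, OO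
Why: Hydroboration–oxidation: 9-BBN adds anti-Markovnikov to the terminal alkene and reduces the enone carbonyl in 1,2-fashion, while the ring alkene beside the quaternary carbon is too hindered to react; the carbinol epimers converge in step 7.

Step 7
Reactants: 12 (4S)-4-(3-hydroxypropyl)-4-methylcyclohex-2-en-1-ol
Product: 13 (S)-3-(1-methyl-4-oxocyclohex-2-en-1-yl)propanal
Conditions: Dess–Martin periodinane (2.5 equiv), NaHCO3, CH2Cl2, 0 → 23 °C
Reagents that add atoms: none
Why: Dess–Martin oxidation should convert the primary alcohol into the aldehyde and the allylic alcohol back into the enone in one buffered operation.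

Step 8
Reactants: 13 (S)-3-(1-methyl-4-oxocyclohex-2-en-1-yl)propanal; 14 dimethyl malonate
Product: 16 dimethyl (2R,4aS,8aR)-2-hydroxy-4a-methyl-7-oxooctahydronaphthalene-1,1(2H)-dicarboxylate (cis-fused; labdane numbering: 3α-hydroxy-7-oxo-4,4-diester), via Michael adduct 15 (not isolated)
Conditions: dimethyl malonate (1.2 equiv), MgBr2·OEt2 (1.5 equiv), Et3N (2.5 equiv), CH2Cl2, 0 → 23 °C; aq NH4Cl
Reagents that add atoms: dimethyl malonate (compound 14), COC(=O)CC(=O)OC
Why: MgBr2/Et3N soft-enolises the malonate, which adds to C5 of the magnesium-activated enone to give 15, and the now tertiary malonate C–H is enolised again and adds to the C3 aldehyde; the closest known reaction type is the base-mediated tandem Michael–aldol [5+1] annulation of malonates with enone aldehydes. Ring A closes by a 6-(enolexo)-exo-trig aldol through a chair transition state. C5 is controlled by C10: the magnesium that carries the malonate is also held by the aldehyde oxygen of the arm, so C4 should be delivered to the arm face of C5, anti to the pseudo-axial C20 methyl, which gives the cis ring fusion, while unassisted addition on the methyl face is reversible. C3 is controlled thermodynamically by aldol/retro-aldol equilibration: in the chair of ring A that keeps C20 axial and C4 on an equatorial bond of ring B, the magnesium-bound O3 is equatorial and cis to C20, whereas its epimer would hold O3 syn-axial to C6. The step needs C–C bond formation at C5 to win over condensation at the aldehyde and needs the cis fusion: C4 becomes quaternary on ring closure, so the aldolate cannot lose water, and the chelate of O3, magnesium and an ester carbonyl holds the product against retro-aldol and retro-Michael reversal.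

Step 9
Reactants: 16 cis-fused 3α-hydroxy-7-oxo-4,4-diester
Product: 17 3-O-tert-butyldimethylsilyl ether of 16
Conditions: TBSOTf (1.3 equiv), 2,6-lutidine, CH2Cl2, −78 → 0 °C
Reagents that add atoms: tert-butyldimethylsilyl triflate, CC(C)(C)[Si](C)(C)OS(=O)(=O)C(F)(F)F
Why: Silylation of the hindered secondary alcohol with the silyl triflate and a non-nucleophilic base blocks retro-aldol cleavage in the basic steps that follow.

Step 10
Reactants: 17 3-O-TBS ether of 16
Product: 19 C8–C9 enone of 17 (7-oxo-8-ene; stereocentres C3, C5 and C10 as in 17), via lithium enolate 18 (not isolated)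
Conditions: LiN(i-Pr)2 (1.1 equiv), THF, −78 °C; then t-BuN=S(Cl)Ph, −78 °C
Reagents that add atoms: none
Why: Kinetic deprotonation by the bulky amide should occur at C8, the α-methylene remote from the C4 quaternary centre, and the Mukaiyama dehydrogenation (S-attack of the enolate on the sulfinimidoyl chloride, then syn-elimination of the sulfenamide) gives the C8–C9 enone.

Step 11
Reactants: 19 C8–C9 enone
Product: 20 C7–C8 trimethylsilyl enol ether carrying a 9α-vinyl group (vinyl cis to C20)
Conditions: CH2=CHMgBr (2.5 equiv), CuBr·SMe2 (15 mol %), Me3SiCl, HMPA, THF, −78 → −40 °C; Et3N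
Reagents that add atoms: vinylmagnesium bromide, C=C[Mg]Br; chlorotrimethylsilane, C[Si](C)(C)Cl
Why: Copper-catalysed, Me3SiCl-accelerated conjugate addition of the vinyl Grignard reagent should occur at C9 on the convex face of the cis-decalin, anti to the C1–C10 bond, which places the vinyl group cis to C20, and the enolate is trapped regiospecifically as the C7–C8 silyl enol ether.

Step 12
Reactants: 20 9α-vinyl silyl enol ether
Product: 23 9α-vinyl-8(17)-methylene-7-ketone (3α-OTBS and 4,4-diester unchanged), via Mannich base 21 (not isolated), via ammonium iodide 22 (not isolated)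
Conditions: CH2=NMe2+ I− (Eschenmoser's salt), CH2Cl2, 23 °C; then MeI, 23 °C; then aq NaHCO3, 23 °C
Reagents that add atoms: dimethylmethyleneammonium iodide, C=[N+](C)C.[I-]
Why: Mannich reaction of the silyl enol ether at C8, then quaternisation and E1cB loss of trimethylamine (Eschenmoser methylenation), should give the exocyclic enone, the C8 configuration being erased.

Step 13
Reactants: 23 8(17)-methylene-7-ketone
Product: 24 C7 allylic alcohol (mixture of C7 epimers)
Conditions: NaBH4, CeCl3·7H2O, MeOH, −78 → 0 °C
Reagents that add atoms: none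
Why: Luche reduction gives selective 1,2-reduction of the enone in the presence of the esters and alkenes; the C7 configuration is irrelevant because the oxygen is removed in step 15.

Step 14
Reactants: 24 C7 allylic alcohol
Product: 25 C7 allylic methyl carbonate
Conditions: ClCO2Me, pyridine, DMAP (cat.), CH2Cl2, 0 °C
Reagents that add atoms: methyl chloroformate, COC(=O)Cl
Why: Acylation of the allylic alcohol installs the leaving group needed for π-allyl formation.

Step 15
Reactants: 25 C7 allylic methyl carbonate
Product: 26 diester with 8(17)-exocyclic methylene, C7 as CH2, 9α-vinyl and 3α-OTBS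
Conditions: Pd(OAc)2 (5 mol %), n-Bu3P (20 mol %), HCO2H, Et3N, THF, 40 °C
Reagents that add atoms: none
Why: Tsuji–Mandai formate reduction: ionisation gives the C7–C8–C17 π-allyl palladium formate and, with n-Bu3P, hydride is delivered to the more substituted terminus C7, which returns the exocyclic C8=C17 alkene and leaves C7 as CH2.

Step 16
Reactants: 26 exocyclic-methylene diester
Product: 27 18,19-diol (C4 bearing two CH2OH groups)
Conditions: i-Bu2AlH (6 equiv), CH2Cl2, −78 → 0 °C; aq KNaC4H4O6 (tartrate)
Reagents that add atoms: none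
Why: Hydride reduction of both hindered esters to the 1,3-diol; the aluminium alkoxides are weakly basic, so silyl migration is not expected, and the alkenes are inert.

Step 17
Reactants: 27 18,19-diol
Product: 28 18,19-acetonide (spiro-1,3-dioxane at C4)
Conditions: Me2C(OMe)2, PPTS (cat.), CH2Cl2, 23 °C
Reagents that add atoms: 2,2-dimethoxypropane, COC(C)(C)OC
Why: Acid-catalysed transacetalisation ties the two CH2OH groups into a six-membered acetonide, and C4 remains non-stereogenic.

Step 18
Reactants: 28 18,19-acetonide
Product: 30 C12 primary alcohol (C9–CH2CH2OH), via alkylborane 29 (not isolated)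
Conditions: Sia2BH (from BH3·SMe2 and 2-methylbut-2-ene; 1.5 equiv), THF, 0 °C; then 3 M aq NaOH, 30% H2O2, 0 °C
Reagents that add atoms: hydrogen peroxide, OO
Why: Hydroboration–oxidation with the bulky dialkylborane, which reacts with the monosubstituted vinyl group much faster than with the hindered 1,1-disubstituted C8=C17 alkene, should give the anti-Markovnikov alcohol.

Step 19
Reactants: 30 C12 primary alcohol
Product: 31 C12 primary iodide
Conditions: I2, PPh3, imidazole, CH2Cl2, 0 → 23 °C
Reagents that add atoms: iodine, II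
Why: Appel-type iodination (Garegg–Samuelsson conditions) through the alkoxyphosphonium salt, with imidazole buffering the medium for the acetal and the silyl ether.

Step 20
Reactants: 32 α-bromo-γ-butyrolactone (3-bromooxolan-2-one, racemic)
Product: 33 α-(phenylthio)-γ-butyrolactone (3-(phenylsulfanyl)oxolan-2-one, racemic)
Conditions: PhSH, Et3N, CH2Cl2, 0 → 23 °C
Reagents that add atoms: thiophenol, Sc1ccccc1
Why: SN2 displacement of the activated α-bromide by the thiolate.

Step 21
Reactants: 31 C12 primary iodide; 33 α-(phenylthio)-γ-butyrolactone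
Product: 35 C13-alkylated α-(phenylthio) lactone (mixture of C13 epimers), via potassium enolate 34 (not isolated)
Conditions: 33, KN(SiMe3)2, THF, −78 °C; then 31, DMPU, −78 → 23 °C
Reagents that add atoms: α-(phenylthio)-γ-butyrolactone (compound 33), O=C1OCCC1Sc1ccccc1
Why: SN2 alkylation of the sulfur-stabilised lactone enolate with the unhindered primary iodide forms C12–C13, and the new C13 centre is erased in step 22.

Step 22
Reactants: 35 C13-alkylated α-(phenylthio) lactone
Product: 37 3-O-TBS-18,19-O-isopropylidene derivative of the target (α-alkyl butenolide), via sulfoxide 36 (not isolated)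
Conditions: mCPBA (1.0 equiv), CH2Cl2, −78 °C; then toluene, CaCO3, 110 °C
Reagents that add atoms: none
Why: Chemoselective sulfide oxidation at low temperature, then thermal syn-elimination of the sulfoxide toward the ring methylene C14, should give the endocyclic butenolide, the usual outcome for α-alkyl-α-sulfinyl γ-lactones.

Step 23
Reactants: 37 protected target
Product: 38 target, 3-[2-[(1R,4aR,6R,8aS)-6-hydroxy-5,5-bis(hydroxymethyl)-8a-methyl-2-methylidenedecahydronaphthalen-1-yl]ethyl]furan-2(5H)-one
Conditions: 48% aq HF, MeCN, 0 → 23 °C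
Reagents that add atoms: none
Why: Aqueous HF should cleave the acetonide and the silyl ether together (acetal hydrolysis and fluoride-assisted desilylation) without opening the butenolide or isomerising the exocyclic alkene.

**Compound list**

1 | cyclohexane-1,3-dione | O=C1CCCC(=O)C1 | starting material
2 | 3-isobutoxycyclohex-2-en-1-one | CC(C)COC1=CC(=O)CCC1 | intermediate
3 | allyl chloroformate | C=CCOC(=O)Cl | starting material
4 | lithium 5-isobutoxycyclohexa-1,5-dien-1-olate (α'-enolate of 2; not isolated) | CC(C)COC1=CC(O[Li])=CCC1 | intermediate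
5 | allyl 4-isobutoxy-2-oxocyclohex-3-ene-1-carboxylate | C=CCOC(=O)C1CCC(OCC(C)C)=CC1=O | intermediate
6 | iodomethane | CI | starting material
7 | allyl 4-isobutoxy-1-methyl-2-oxocyclohex-3-ene-1-carboxylate (racemic) | C=CCOC(=O)C1(C)CCC(OCC(C)C)=CC1=O | intermediate
8 | (R)-6-allyl-3-isobutoxy-6-methylcyclohex-2-en-1-one | C=CC[C@@]1(C)CCC(OCC(C)C)=CC1=O | intermediate
9 | (6R)-6-allyl-3-isobutoxy-6-methylcyclohex-2-en-1-ol (C1 epimers; not isolated) | C=CC[C@@]1(C)CCC(OCC(C)C)=CC1O | intermediate
10 | (R)-4-allyl-4-methylcyclohex-2-en-1-one | C=CC[C@@]1(C)CCC(=O)C=C1 | intermediate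
11 | bis(9-BBN) adduct of 10: B-alkyl at the chain terminus, B-alkoxy at the ring carbinol (not isolated) | B1(CCC[C@@]5(C)CCC(OB3C4CCCC3CCC4)C=C5)C2CCCC1CCC2 | intermediate
12 | (4S)-4-(3-hydroxypropyl)-4-methylcyclohex-2-en-1-ol (C1 epimers) | OCCC[C@@]1(C)CCC(O)C=C1 | intermediate
13 | (S)-3-(1-methyl-4-oxocyclohex-2-en-1-yl)propanal | O=CCC[C@@]1(C)CCC(=O)C=C1 | intermediate
14 | dimethyl malonate | COC(=O)CC(=O)OC | starting material
15 | dimethyl 2-[(1S,2S)-2-methyl-5-oxo-2-(3-oxopropyl)cyclohexyl]propanedioate (malonate cis to the arm; not isolated) | O=CCC[C@@]1(C)CCC(=O)C[C@H]1C(C(=O)OC)C(=O)OC | intermediate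
16 | dimethyl (2R,4aS,8aR)-2-hydroxy-4a-methyl-7-oxooctahydronaphthalene-1,1(2H)-dicarboxylate (cis-fused; 3α-OH, 5α-H, 10α-Me) | C1C(=O)C[C@H]2C(C(=O)OC)(C(=O)OC)[C@H](O)CC[C@@]2(C)C1 | intermediate
17 | 3-O-tert-butyldimethylsilyl ether of 16 | C1C(=O)C[C@H]2C(C(=O)OC)(C(=O)OC)[C@H](O[Si](C)(C)C(C)(C)C)CC[C@@]2(C)C1 | intermediate
18 | lithium C7–C8 enolate of 17 (not isolated) | C1=C(O[Li])C[C@H]2C(C(=O)OC)(C(=O)OC)[C@H](O[Si](C)(C)C(C)(C)C)CC[C@@]2(C)C1 | intermediate
19 | C8–C9 enone of 17 (7-oxo-8-ene) | C1=CC(=O)C[C@H]2C(C(=O)OC)(C(=O)OC)[C@H](O[Si](C)(C)C(C)(C)C)CC[C@@]12C | intermediate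
20 | C7–C8 trimethylsilyl enol ether with 9α-vinyl (3α-OTBS, 4,4-diester) | C1=C(O[Si](C)(C)C)C[C@H]2C(C(=O)OC)(C(=O)OC)[C@H](O[Si](C)(C)C(C)(C)C)CC[C@@]2(C)[C@@H]1C=C | intermediate
21 | 8-(dimethylaminomethyl)-9α-vinyl-7-ketone (C8 epimers; not isolated) | CN(C)CC1C(=O)C[C@H]2C(C(=O)OC)(C(=O)OC)[C@H](O[Si](C)(C)C(C)(C)C)CC[C@@]2(C)[C@@H]1C=C | intermediate
22 | trimethylammonium iodide of 21 (not isolated) | C[N+](C)(C)CC1C(=O)C[C@H]2C(C(=O)OC)(C(=O)OC)[C@H](O[Si](C)(C)C(C)(C)C)CC[C@@]2(C)[C@@H]1C=C.[I-] | intermediate
23 | 9α-vinyl-8(17)-methylene-7-ketone (3α-OTBS, 4,4-diester) | C=C1C(=O)C[C@H]2C(C(=O)OC)(C(=O)OC)[C@H](O[Si](C)(C)C(C)(C)C)CC[C@@]2(C)[C@@H]1C=C | intermediate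
24 | C7 allylic alcohol of 23 (C7 epimers) | C=C1C(O)C[C@H]2C(C(=O)OC)(C(=O)OC)[C@H](O[Si](C)(C)C(C)(C)C)CC[C@@]2(C)[C@@H]1C=C | intermediate
25 | C7 methyl carbonate of 24 | C=C1C(OC(=O)OC)C[C@H]2C(C(=O)OC)(C(=O)OC)[C@H](O[Si](C)(C)C(C)(C)C)CC[C@@]2(C)[C@@H]1C=C | intermediate
26 | 8(17)-methylene, 9α-vinyl, 3α-OTBS 4,4-diester (C7 = CH2) | C=C1CC[C@H]2C(C(=O)OC)(C(=O)OC)[C@H](O[Si](C)(C)C(C)(C)C)CC[C@@]2(C)[C@@H]1C=C | intermediate
27 | 18,19-diol from 26 | C=C1CC[C@H]2C(CO)(CO)[C@H](O[Si](C)(C)C(C)(C)C)CC[C@@]2(C)[C@@H]1C=C | intermediate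
28 | 18,19-acetonide of 27 (spiro-1,3-dioxane at C4) | C=C1CC[C@H]2C3(COC(C)(C)OC3)[C@H](O[Si](C)(C)C(C)(C)C)CC[C@@]2(C)[C@@H]1C=C | intermediate
29 | C12 bis(3-methylbutan-2-yl)borane from 28 (not isolated) | C=C1CC[C@H]2C3(COC(C)(C)OC3)[C@H](O[Si](C)(C)C(C)(C)C)CC[C@@]2(C)[C@@H]1CCB(C(C)C(C)C)C(C)C(C)C | intermediate
30 | C12 primary alcohol | C=C1CC[C@H]2C3(COC(C)(C)OC3)[C@H](O[Si](C)(C)C(C)(C)C)CC[C@@]2(C)[C@@H]1CCO | intermediate
31 | C12 primary iodide | C=C1CC[C@H]2C3(COC(C)(C)OC3)[C@H](O[Si](C)(C)C(C)(C)C)CC[C@@]2(C)[C@@H]1CCI | intermediate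
32 | α-bromo-γ-butyrolactone (racemic) | O=C1OCCC1Br | starting material
33 | α-(phenylthio)-γ-butyrolactone (racemic) | O=C1OCCC1Sc1ccccc1 | intermediate
34 | potassium enolate of 33 (not isolated) | [K]OC1=C(Sc2ccccc2)CCO1 | intermediate
35 | C13-alkylated α-(phenylthio) lactone (C13 epimers) | C=C1CC[C@H]2C3(COC(C)(C)OC3)[C@H](O[Si](C)(C)C(C)(C)C)CC[C@@]2(C)[C@@H]1CCC1(Sc2ccccc2)CCOC1=O | intermediate
36 | sulfoxide of 35 (not isolated) | C=C1CC[C@H]2C3(COC(C)(C)OC3)[C@H](O[Si](C)(C)C(C)(C)C)CC[C@@]2(C)[C@@H]1CCC1(S(=O)c2ccccc2)CCOC1=O | intermediate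
37 | 3-O-TBS-18,19-O-isopropylidene derivative of the target | C=C1CC[C@H]2C3(COC(C)(C)OC3)[C@H](O[Si](C)(C)C(C)(C)C)CC[C@@]2(C)[C@@H]1CCC1=CCOC1=O | intermediate
38 | CNP0146463.1, (3R,5R,9R,10S) in labdane numbering | C=C1CC[C@H]2C(CO)(CO)[C@H](O)CC[C@@]2(C)[C@@H]1CCC1=CCOC1=O | target

**Step count**

Total: 23 steps. Longest linear sequence: 22 steps (steps 1–19 and 21–23); step 20 is a one-step side branch.

**Steps most likely to fail**

1. Step 8. The malonate may add to the free aldehyde and lose water before any conjugate addition; conjugate addition at the neopentyl C5 may be slow or take place on the methyl face, eroding the cis fusion; and retro-aldol equilibration may settle on the C3 epimer, since the two chairs of the cis-decalin are close in energy. Fallback, from 13 back to 16: the two bonds are made in separate flasks with the malonate first tied to the arm. Magnesium-mediated aldol addition of 14 to the aldehyde of 13 with in situ silylation (MgBr2·OEt2, Et3N, Me3SiCl, EtOAc) should give the silylated aldol adduct F1. A catalytic carbonate base (Cs2CO3, MeCN) should then close ring A by intramolecular 6-exo-trig conjugate addition, which can reach C5 only on the arm face, to give the cis-fused trimethylsilyl ether F2. Methanolysis with citric acid returns 16; the C3 epimers are separated at this stage and the unwanted one is re-equilibrated under the magnesium conditions of step 8.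

2. Step 10. Deprotonation may not discriminate between C8 and C6, so that dehydrogenation runs toward C5–C6. Fallback, from 17 back to 23: regiocontrol is handed to a reversible acylation. Claisen formylation (HCO2Et, NaH, THF) should settle at the less hindered C8 and give the 8-hydroxymethylene ketone F3. Dehydrogenation with DDQ in dioxane gives the 8-formyl-8-en-7-one F4, a doubly activated acceptor that takes up the vinyl cuprate (CH2=CHMgBr, CuBr·SMe2, THF, −78 °C) at C9 on the convex face to give the 9α-vinyl β-keto aldehyde F5. Aqueous formaldehyde with K2CO3 (hydroxymethylation at C8, then deformylation and loss of hydroxide) gives the methylene ketone 23, so steps 10–12 are bypassed.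

3. Step 18. The borane may also add to the exocyclic C8=C17 alkene, giving diol mixtures. Fallback, from 28 back to 31: hydrozirconation with Cp2Zr(H)Cl in THF, which is far more sensitive to alkene substitution than hydroboration, should engage only the vinyl group and give the C12 alkylzirconocene chloride F6; iodinolysis with I2 gives iodide 31 directly, so step 19 is bypassed as well.

**Further compounds**

F1 | step 8 | silylated aldol adduct, dimethyl 2-[3-[(1S)-1-methyl-4-oxocyclohex-2-en-1-yl]-1-(trimethylsilyloxy)propyl]propanedioate (C3 epimers) | COC(=O)C(C(=O)OC)C(O[Si](C)(C)C)CC[C@@]1(C)CCC(=O)C=C1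
F2 | step 8 | cis-fused trimethylsilyl ether of 16 | C1C(=O)C[C@H]2C(C(=O)OC)(C(=O)OC)[C@H](O[Si](C)(C)C)CC[C@@]2(C)C1
F3 | step 10 | 8-hydroxymethylene ketone from 17 | OC=C1C(=O)C[C@H]2C(C(=O)OC)(C(=O)OC)[C@H](O[Si](C)(C)C(C)(C)C)CC[C@@]2(C)C1
F4 | step 10 | 8-formyl-8-en-7-one | C1=C(C=O)C(=O)C[C@H]2C(C(=O)OC)(C(=O)OC)[C@H](O[Si](C)(C)C(C)(C)C)CC[C@@]12C
F5 | step 10 | 9α-vinyl β-keto aldehyde (8-formyl-7-ketone, C8 epimers or enol) | O=CC1C(=O)C[C@H]2C(C(=O)OC)(C(=O)OC)[C@H](O[Si](C)(C)C(C)(C)C)CC[C@@]2(C)[C@@H]1C=C
F6 | step 18 | C12 alkylzirconocene chloride from 28 | C=C1CC[C@H]2C3(COC(C)(C)OC3)[C@H](O[Si](C)(C)C(C)(C)C)CC[C@@]2(C)[C@@H]1CC[Zr](Cl)(C1C=CC=C1)C1C=CC=C1
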